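## Retrosynthetic overview

1. Target ⇐ tert‑butyl ester cleavage, O8 tigloylation and C8 ketone reduction ⇐ 8‑oxo elemanolide ⇐ 8α‑aminoxy elemanolide (the aminoxy group is a removable chirality relay).
2. Cyclohexane ring (formed last): chair Cope rearrangement of an (E,E)‑germacra‑1(10),4‑dien‑12,6‑olide, C5–C10 bond.
3. Ten‑membered carbocycle (formed first) and γ‑lactone (second): one CrCl2‑mediated closure of an acyclic 2‑(bromomethyl)enoate onto the C6 enal makes the C6–C7 bond (the farnesyl C1–C10 bond of germacrene biosynthesis); the C6 alkoxide then lactonises on C12.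
4. Acyclic C15 chain: two Morita–Baylis–Hillman reactions (tert‑butyl acrylate with glyoxal monoacetal; methyl acrylate), two Claisen rearrangements, one isopropenyl Grignard addition and one organocatalytic α‑oxyamination, which sets C8, the single stereocentre carried into the ring closure.

Assumption: positions are given in germacrane/elemane numbering (lactone C12/O6, carboxyl C15; target = 5R,6R,7R,8R,10S); the sense of induction of the imidazolidinone in step 5 follows the usual shielding model, and its antipode would be used if the sense proved opposite.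

## Route

Step 1
Reactants: 1 tert‑butyl acrylate, 2 2,2‑dimethoxyacetaldehyde (60 wt% in water)
Product: 3 tert‑butyl 3‑hydroxy‑4,4‑dimethoxy‑2‑methylidenebutanoate (racemic)
Conditions: DABCO (1 equiv), 1,4‑dioxane/H2O 1:1, 25 °C, 48 h
Reagents that add atoms: 2,2‑dimethoxyacetaldehyde 2, COC(OC)C=O
Why: Morita–Baylis–Hillman reaction of an acrylate with an activated α,α‑dialkoxy aldehyde; the carbinol centre is racemic and is erased in step 2.

Step 2
Reactants: 3 tert‑butyl 3‑hydroxy‑4,4‑dimethoxy‑2‑methylidenebutanoate, 4 trimethyl orthoacetate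
Product: 6 1‑tert‑butyl 5‑methyl (2Z)‑2‑(2,2‑dimethoxyethylidene)pentanedioate, via ketene acetal 5 (not isolated)
Conditions: MeC(OMe)3 (6 equiv), EtCO2H (5 mol%), toluene, 115 °C, MeOH distilled off
Reagents that add atoms: trimethyl orthoacetate 4, CC(OC)(OC)OC
Why: Johnson–Claisen rearrangement through a chair transition state with the acetal carbon pseudo‑equatorial; for ester‑derived Baylis–Hillman alcohols this places the aldehyde‑derived carbon cis to the ester (Z), which is the C4=C5 geometry with C6 cis to C15 needed for an E,E ten‑membered ring.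

Step 3
Reactants: 6 1‑tert‑butyl 5‑methyl (2Z)‑2‑(2,2‑dimethoxyethylidene)pentanedioate, 7 isopropenylmagnesium bromide
Product: 9 tert‑butyl (2Z)‑2‑(2,2‑dimethoxyethylidene)‑5‑hydroxy‑6‑methylhept‑6‑enoate (racemic), via aldehyde 8 (not isolated)
Conditions: i‑Bu2AlH (1.05 equiv), CH2Cl2, −78 °C; then isopropenylmagnesium bromide (2.5 equiv, THF), −78 → 0 °C
Reagents that add atoms: isopropenylmagnesium bromide 7, C=C(C)[Mg]Br
Why: tandem DIBAL half‑reduction/Grignard addition: the unhindered methyl ester is reduced to its aluminium hemiacetal (the conjugated tert‑butyl ester is much slower) and the released aldehyde takes up the Grignard reagent in the same flask; the new carbinol is racemic and is erased in step 4.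

Step 4
Reactants: 9 tert‑butyl (2Z)‑2‑(2,2‑dimethoxyethylidene)‑5‑hydroxy‑6‑methylhept‑6‑enoate, 10 ethyl vinyl ether
Product: 12 tert‑butyl (2Z,5E)‑2‑(2,2‑dimethoxyethylidene)‑6‑methyl‑9‑oxonon‑5‑enoate, via allyl vinyl ether 11 (not isolated)
Conditions: ethyl vinyl ether (solvent), Hg(OAc)2 (0.2 equiv), reflux, 24 h; concentrate; toluene, 130 °C (sealed), 6 h
Reagents that add atoms: ethyl vinyl ether 10, C=COCC
Why: transvinylation followed by aliphatic Claisen rearrangement; the chair transition state with the chain pseudo‑equatorial gives the E trisubstituted C1=C10 olefin (about 9:1 or better), the classical isoprenoid chain extension.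

Step 5
Reactants: 12 tert‑butyl (2Z,5E)‑2‑(2,2‑dimethoxyethylidene)‑6‑methyl‑9‑oxonon‑5‑enoate, 13 TEMPO
Product: 14 tert‑butyl (2Z,5E,8S)‑2‑(2,2‑dimethoxyethylidene)‑6‑methyl‑9‑oxo‑8‑[(2,2,6,6‑tetramethylpiperidin‑1‑yl)oxy]non‑5‑enoate
Conditions: TEMPO (1.5 equiv), (2S,5S)‑5‑benzyl‑2‑tert‑butyl‑3‑methylimidazolidin‑4‑one·TFA (20 mol%), CuCl2 (10 mol%), air, acetone, −10 °C
Reagents that add atoms: TEMPO 13, CC1(C)CCCC(C)(C)N1[O]
Why: enamine‑catalysed enantioselective α‑oxyamination of an aldehyde (CuCl2/air turnover); the benzyl group of the imidazolidinone shields one enamine face, so the C–O bond forms to give the 8S centre as a configurationally stable, non‑migrating aminoxy ether.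

Step 6
Reactants: 14 tert‑butyl (2Z,5E,8S)‑2‑(2,2‑dimethoxyethylidene)‑6‑methyl‑9‑oxo‑8‑[(2,2,6,6‑tetramethylpiperidin‑1‑yl)oxy]non‑5‑enoate, 15 methyl acrylate
Product: 16 1‑tert‑butyl 11‑methyl (2Z,5E,8S)‑2‑(2,2‑dimethoxyethylidene)‑9‑hydroxy‑6‑methyl‑10‑methylidene‑8‑[(2,2,6,6‑tetramethylpiperidin‑1‑yl)oxy]undec‑5‑enedioate (both C9 epimers)
Conditions: methyl acrylate (10 equiv), DABCO (1 equiv), MeOH (2 equiv), 25 °C, 3 d
Reagents that add atoms: methyl acrylate 15, C=CC(=O)OC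
Why: Morita–Baylis–Hillman reaction of an α‑heteroatom‑activated aldehyde; the new carbinol (C7) forms as a mixture, which does not matter because it is erased in step 7, and the aminoxy group at C8 can neither migrate nor eliminate.

Step 7
Reactants: 16 1‑tert‑butyl 11‑methyl (2Z,5E,8S)‑2‑(2,2‑dimethoxyethylidene)‑9‑hydroxy‑6‑methyl‑10‑methylidene‑8‑[(2,2,6,6‑tetramethylpiperidin‑1‑yl)oxy]undec‑5‑enedioate, 17 N‑bromosuccinimide
Product: 18 1‑tert‑butyl 11‑methyl (2Z,5E,8S,9Z)‑10‑(bromomethyl)‑2‑(2,2‑dimethoxyethylidene)‑6‑methyl‑8‑[(2,2,6,6‑tetramethylpiperidin‑1‑yl)oxy]undeca‑5,9‑dienedioate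
Conditions: NBS (1.3 equiv), Me2S (1.5 equiv), CH2Cl2, 0 → 25 °C
Reagents that add atoms: N‑bromosuccinimide 17, O=C1CCC(=O)N1Br
Why: Corey–Kim‑type activation of the Baylis–Hillman alcohol and SN2′ attack of bromide give the (Z)‑2‑(bromomethyl)‑2‑enoate, the standard allylic transposition of these adducts.

Step 8
Reactants: 18 1‑tert‑butyl 11‑methyl (2Z,5E,8S,9Z)‑10‑(bromomethyl)‑2‑(2,2‑dimethoxyethylidene)‑6‑methyl‑8‑[(2,2,6,6‑tetramethylpiperidin‑1‑yl)oxy]undeca‑5,9‑dienedioate, 19 water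
Product: 20 1‑tert‑butyl 11‑methyl (2Z,5E,8S,9Z)‑10‑(bromomethyl)‑6‑methyl‑2‑(2‑oxoethylidene)‑8‑[(2,2,6,6‑tetramethylpiperidin‑1‑yl)oxy]undeca‑5,9‑dienedioate
Conditions: LiBF4 (2 equiv), MeCN/H2O 50:1, 25 °C
Reagents that add atoms: water 19, O
Why: mild Lewis‑acid acetal hydrolysis releases the C6 enal without touching the tert‑butyl ester, the allylic bromide or the Z olefin.

Step 9
Reactants: 20 1‑tert‑butyl 11‑methyl (2Z,5E,8S,9Z)‑10‑(bromomethyl)‑6‑methyl‑2‑(2‑oxoethylidene)‑8‑[(2,2,6,6‑tetramethylpiperidin‑1‑yl)oxy]undeca‑5,9‑dienedioate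
Product: 23 tert‑butyl 8α‑[(2,2,6,6‑tetramethylpiperidin‑1‑yl)oxy]elema‑1,3,11(13)‑trien‑12,6α‑olid‑15‑oate, via cyclodecadienol ester 21 (not isolated), via germacranolide 22 (not isolated)
Conditions: CrCl2 (5 equiv), THF, 0.003 M (slow addition of 20), 25 °C; aqueous work‑up; then toluene, 90 °C, 6 h
Reagents that add atoms: none
Why: Nozaki–Hiyama–Kishi‑type intramolecular carbonyl allylation (the allylchromium adds to the C6 aldehyde through a chair transition state with C5 and C8 equatorial and the bulky aminoxy group anti to the forming C6–C7 bond, giving the 6,7‑anti and 7,8‑trans relationships), then the chromium alkoxide closes the trans‑fused γ‑lactone on the methyl ester and, on heating, the (E,E)‑cyclodeca‑1,5‑diene undergoes a chair Cope rearrangement (accelerated by the ester at C4, the 2‑position of the 1,5‑diene) that sets C5 and C10.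

Step 10
Reactants: 23 tert‑butyl 8α‑[(2,2,6,6‑tetramethylpiperidin‑1‑yl)oxy]elema‑1,3,11(13)‑trien‑12,6α‑olid‑15‑oate
Product: 25 tert‑butyl 8‑oxoelema‑1,3,11(13)‑trien‑12,6α‑olid‑15‑oate, via N‑oxide 24 (not isolated)
Conditions: mCPBA (2.0 equiv), NaHCO3, CH2Cl2, 0 °C, short reaction time
Reagents that add atoms: none
Why: N‑oxidation of the alkoxyamine followed by spontaneous Cope‑type elimination (the known oxidative cleavage of TEMPO ethers to carbonyls) removes the relay stereocentre after it has set C5, C6, C7 and C10; the vinyl group and the two electron‑poor alkenes are epoxidised far more slowly.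

Step 11
Reactants: 25 tert‑butyl 8‑oxoelema‑1,3,11(13)‑trien‑12,6α‑olid‑15‑oate
Product: 26 tert‑butyl 8β‑hydroxyelema‑1,3,11(13)‑trien‑12,6α‑olid‑15‑oate
Conditions: (S)‑2‑methyl‑CBS‑oxazaborolidine (0.5 equiv), catecholborane (2 equiv), toluene, −78 → −40 °C
Reagents that add atoms: none
Why: Corey–Bakshi–Shibata reduction in which reagent control (C7 is the larger flank) and substrate control (the axial C10 methyl blocks the β face) are matched, so hydride arrives from the α face and gives the axial 8β (8R) alcohol; catecholborane leaves the vinyl group, the acrylate and the α‑methylene lactone untouched, and any 8α epimer can be re‑oxidised.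

Step 12
Reactants: 26 tert‑butyl 8β‑hydroxyelema‑1,3,11(13)‑trien‑12,6α‑olid‑15‑oate, 27 tigloyl chloride
Product: 28 tert‑butyl 8β‑tigloyloxyelema‑1,3,11(13)‑trien‑12,6α‑olid‑15‑oate
Conditions: tigloyl chloride (3 equiv), DMAP (1 equiv), Et3N (4 equiv), CH2Cl2, 40 °C
Reagents that add atoms: tigloyl chloride 27, C/C=C(\C)C(=O)Cl
Why: DMAP‑catalysed acylation of the axial secondary alcohol with retention at C8; the E olefin of the tiglate is the stable isomer and does not scramble.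

Step 13
Reactants: 28 tert‑butyl 8β‑tigloyloxyelema‑1,3,11(13)‑trien‑12,6α‑olid‑15‑oate
Product: 29 8β‑tigloyloxyelema‑1,3,11(13)‑trien‑12,6α‑olid‑15‑oic acid (CNP0256928.1)
Conditions: TFA/CH2Cl2 1:4, 0 → 25 °C
Reagents that add atoms: none
Why: acidolysis of the tert‑butyl ester (loss of isobutene) leaves the tiglate, the lactone and all five stereocentres untouched.

## Compound list

1 | tert‑butyl acrylate | C=CC(=O)OC(C)(C)C | starting material
2 | 2,2‑dimethoxyacetaldehyde (60 wt% in water) | COC(OC)C=O | starting material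
3 | tert‑butyl 3‑hydroxy‑4,4‑dimethoxy‑2‑methylidenebutanoate (racemic) | C=C(C(=O)OC(C)(C)C)C(O)C(OC)OC | intermediate
4 | trimethyl orthoacetate | CC(OC)(OC)OC | starting material
5 | mixed ketene acetal, tert‑butyl 4,4‑dimethoxy‑3‑[(1‑methoxyethenyl)oxy]‑2‑methylidenebutanoate | C=C(OC)OC(C(OC)OC)C(=C)C(=O)OC(C)(C)C | intermediate
6 | 1‑tert‑butyl 5‑methyl (2Z)‑2‑(2,2‑dimethoxyethylidene)pentanedioate | COC(=O)CC/C(C(=O)OC(C)(C)C)=C/C(OC)OC | intermediate
7 | isopropenylmagnesium bromide | C=C(C)[Mg]Br | starting material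
8 | tert‑butyl (2Z)‑2‑(2,2‑dimethoxyethylidene)‑5‑oxopentanoate (released from its aluminium hemiacetal) | O=CCC/C(C(=O)OC(C)(C)C)=C/C(OC)OC | intermediate
9 | tert‑butyl (2Z)‑2‑(2,2‑dimethoxyethylidene)‑5‑hydroxy‑6‑methylhept‑6‑enoate (racemic) | C=C(C)C(O)CC/C(C(=O)OC(C)(C)C)=C/C(OC)OC | intermediate
10 | ethyl vinyl ether | C=COCC | starting material
11 | tert‑butyl (2Z)‑2‑(2,2‑dimethoxyethylidene)‑5‑(ethenyloxy)‑6‑methylhept‑6‑enoate | C=COC(CC/C(C(=O)OC(C)(C)C)=C/C(OC)OC)C(C)=C | intermediate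
12 | tert‑butyl (2Z,5E)‑2‑(2,2‑dimethoxyethylidene)‑6‑methyl‑9‑oxonon‑5‑enoate | O=CCC/C(C)=C/CC/C(C(=O)OC(C)(C)C)=C/C(OC)OC | intermediate
13 | TEMPO (2,2,6,6‑tetramethylpiperidin‑1‑oxyl) | CC1(C)CCCC(C)(C)N1[O] | starting material
14 | tert‑butyl (2Z,5E,8S)‑2‑(2,2‑dimethoxyethylidene)‑6‑methyl‑9‑oxo‑8‑[(2,2,6,6‑tetramethylpiperidin‑1‑yl)oxy]non‑5‑enoate | O=C[C@@H](ON1C(C)(C)CCCC1(C)C)C/C(C)=C/CC/C(C(=O)OC(C)(C)C)=C/C(OC)OC | intermediate
15 | methyl acrylate | C=CC(=O)OC | starting material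
16 | 1‑tert‑butyl 11‑methyl (2Z,5E,8S)‑2‑(2,2‑dimethoxyethylidene)‑9‑hydroxy‑6‑methyl‑10‑methylidene‑8‑[(2,2,6,6‑tetramethylpiperidin‑1‑yl)oxy]undec‑5‑enedioate (both C9 epimers) | C=C(C(=O)OC)C(O)[C@@H](ON1C(C)(C)CCCC1(C)C)C/C(C)=C/CC/C(C(=O)OC(C)(C)C)=C/C(OC)OC | intermediate
17 | N‑bromosuccinimide | O=C1CCC(=O)N1Br | starting material
18 | 1‑tert‑butyl 11‑methyl (2Z,5E,8S,9Z)‑10‑(bromomethyl)‑2‑(2,2‑dimethoxyethylidene)‑6‑methyl‑8‑[(2,2,6,6‑tetramethylpiperidin‑1‑yl)oxy]undeca‑5,9‑dienedioate | BrC/C(C(=O)OC)=C\[C@@H](ON1C(C)(C)CCCC1(C)C)C/C(C)=C/CC/C(C(=O)OC(C)(C)C)=C/C(OC)OC | intermediate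
19 | water | O | starting material
20 | 1‑tert‑butyl 11‑methyl (2Z,5E,8S,9Z)‑10‑(bromomethyl)‑6‑methyl‑2‑(2‑oxoethylidene)‑8‑[(2,2,6,6‑tetramethylpiperidin‑1‑yl)oxy]undeca‑5,9‑dienedioate | BrC/C(C(=O)OC)=C\[C@@H](ON1C(C)(C)CCCC1(C)C)C/C(C)=C/CC/C(C(=O)OC(C)(C)C)=C/C=O | intermediate
21 | ten‑membered homoallylic alcohol (formed as its chromium alkoxide): tert‑butyl (1(10)E,4Z)‑6α‑hydroxy‑7β‑[1‑(methoxycarbonyl)ethenyl]‑10‑methyl‑8α‑[(2,2,6,6‑tetramethylpiperidin‑1‑yl)oxy]cyclodeca‑1(10),4‑diene‑4‑carboxylate (germacrane numbering) | C/C1=C\CC/C(C(=O)OC(C)(C)C)=C/[C@@H](O)[C@H](C(=C)C(=O)OC)[C@@H](ON2C(C)(C)CCCC2(C)C)C1 | intermediate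
22 | tert‑butyl 8α‑[(2,2,6,6‑tetramethylpiperidin‑1‑yl)oxy]germacra‑1(10)E,4(ring‑trans),11(13)‑trien‑12,6α‑olid‑15‑oate (6βH,7αH,8βH) | C/C1=C\CC/C(C(=O)OC(C)(C)C)=C/[C@H]2OC(=O)C(=C)[C@@H]2[C@@H](ON3C(C)(C)CCCC3(C)C)C1 | intermediate
23 | tert‑butyl 8α‑[(2,2,6,6‑tetramethylpiperidin‑1‑yl)oxy]elema‑1,3,11(13)‑trien‑12,6α‑olid‑15‑oate (5αH,6βH,7αH,8βH,10β‑methyl) | C=C[C@]1(C)C[C@H](ON3C(C)(C)CCCC3(C)C)[C@H]2C(=C)C(=O)O[C@@H]2[C@H]1C(=C)C(=O)OC(C)(C)C | intermediate
24 | N‑oxide of 23 | C=C[C@]1(C)C[C@H](O[N+]3([O-])C(C)(C)CCCC3(C)C)[C@H]2C(=C)C(=O)O[C@@H]2[C@H]1C(=C)C(=O)OC(C)(C)C | intermediate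
25 | tert‑butyl 8‑oxoelema‑1,3,11(13)‑trien‑12,6α‑olid‑15‑oate (5αH,6βH,7αH,10β‑methyl) | C=C[C@]1(C)CC(=O)[C@H]2C(=C)C(=O)O[C@@H]2[C@H]1C(=C)C(=O)OC(C)(C)C | intermediate
26 | tert‑butyl 8β‑hydroxyelema‑1,3,11(13)‑trien‑12,6α‑olid‑15‑oate | C=C[C@]1(C)C[C@@H](O)[C@H]2C(=C)C(=O)O[C@@H]2[C@H]1C(=C)C(=O)OC(C)(C)C | intermediate
27 | tigloyl chloride, (2E)‑2‑methylbut‑2‑enoyl chloride | C/C=C(\C)C(=O)Cl | starting material
28 | tert‑butyl 8β‑tigloyloxyelema‑1,3,11(13)‑trien‑12,6α‑olid‑15‑oate | C=C[C@]1(C)C[C@@H](OC(=O)/C(C)=C/C)[C@H]2C(=C)C(=O)O[C@@H]2[C@H]1C(=C)C(=O)OC(C)(C)C | intermediate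
29 | 2‑[(3aR,4R,6S,7R,7aR)‑6‑ethenyl‑6‑methyl‑3‑methylidene‑4‑{[(2E)‑2‑methylbut‑2‑enoyl]oxy}‑2‑oxooctahydro‑1‑benzofuran‑7‑yl]prop‑2‑enoic acid (CNP0256928.1) | C=C[C@]1(C)C[C@@H](OC(=O)/C(C)=C/C)[C@H]2C(=C)C(=O)O[C@@H]2[C@H]1C(=C)C(=O)O | target

## Step count and risks

Total steps: 13. Longest linear sequence: 13 (fully linear from 1 and 2).

Steps most likely to fail:

Step 9 (ring‑closure cascade). The closure may give oligomers, syn instead of anti addition, the other face relative to C8, or an incomplete Cope equilibrium. The fallback sets out from 16 and comes back to the route at 23. It replaces the allyl bromide/CrCl2 pair by a palladium‑catalysed umpolung allylation. Compound 16 is acetylated (Ac2O, DMAP, CH2Cl2) to the allylic acetate F1. Its acetal is hydrolysed (LiBF4, wet MeCN) to the acetoxy enal F2. The ring is then closed with Pd(PPh3)4 (10 mol%) and Et2Zn in THF at high dilution, where a π‑allylpalladium is transmetallated to an allylzinc that adds through a cyclic transition state. This mode of ten‑membered ring closure is proven for germacrane skeletons. Lactonisation and heating in toluene give 22 and then 23.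

Step 6 (Baylis–Hillman reaction of the hindered α‑aminoxy aldehyde). The reaction may be very slow and the amine base may erode C8. The fallback sets out from 14 and comes back at 16. It replaces the amine‑catalysed process by addition of a preformed α‑acrylate nucleophile, [1‑(methoxycarbonyl)ethenyl]diisobutylaluminium F3. This is made from methyl propiolate and i‑Bu2AlH with N‑methylmorpholine N‑oxide in THF at 0 °C, adds to hindered aldehydes within hours under non‑basic conditions, and gives 16 directly.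

Step 2 (Z selectivity of the Johnson–Claisen rearrangement with an acetal‑bearing substrate). The fallback sets out from 2 and comes back at 6. It builds the C4=C5 bond by an Ando‑type Horner–Wadsworth–Emmons olefination instead. Diphenyl phosphite and tert‑butyl bromoacetate (Et3N, CH2Cl2) give tert‑butyl (diphenoxyphosphoryl)acetate F4. Conjugate addition of F4 to methyl acrylate 15 (cat. DBU) gives 1‑tert‑butyl 5‑methyl 2‑(diphenoxyphosphoryl)pentanedioate F5. Deprotonation of F5 with NaH in THF at −78 °C and reaction with anhydrous 2 gives 6, the diaryl phosphonate placing the ester cis to the aldehyde‑derived carbon.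

## Further compounds

F1 | step 9 | 1‑tert‑butyl 11‑methyl (2Z,5E,8S)‑9‑acetoxy‑2‑(2,2‑dimethoxyethylidene)‑6‑methyl‑10‑methylidene‑8‑[(2,2,6,6‑tetramethylpiperidin‑1‑yl)oxy]undec‑5‑enedioate | C=C(C(=O)OC)C(OC(C)=O)[C@@H](ON1C(C)(C)CCCC1(C)C)C/C(C)=C/CC/C(C(=O)OC(C)(C)C)=C/C(OC)OC
F2 | step 9 | 1‑tert‑butyl 11‑methyl (2Z,5E,8S)‑9‑acetoxy‑6‑methyl‑10‑methylidene‑2‑(2‑oxoethylidene)‑8‑[(2,2,6,6‑tetramethylpiperidin‑1‑yl)oxy]undec‑5‑enedioate | C=C(C(=O)OC)C(OC(C)=O)[C@@H](ON1C(C)(C)CCCC1(C)C)C/C(C)=C/CC/C(C(=O)OC(C)(C)C)=C/C=O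
F3 | step 6 | [1‑(methoxycarbonyl)ethenyl]diisobutylaluminium | C=C(C(=O)OC)[Al](CC(C)C)CC(C)C
F4 | step 2 | tert‑butyl (diphenoxyphosphoryl)acetate | CC(C)(C)OC(=O)CP(=O)(Oc1ccccc1)Oc1ccccc1
F5 | step 2 | 1‑tert‑butyl 5‑methyl 2‑(diphenoxyphosphoryl)pentanedioate | COC(=O)CCC(C(=O)OC(C)(C)C)P(=O)(Oc1ccccc1)Oc1ccccc1
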